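The flask was closed, stirred and isothermal, and it is the same blue flask whose run I had followed so far.

| flask | substrate | partner | remark | time |
|---|---|---|---|---|
| blue | 0.050 M | 2.5 equiv | the very flask that is asked about, followed so far |  |
| flask | 0.050 M | 2.50 equiv |  | 30 h |

- blue (time / h: target / %, substrate / %): 0.417: 18.9, 0; 0.667: 25.5, 0.3; 1.33: 26.7, 0.3; 2.00: 25.1, 0; 3.00: 23.6, 0; 5.00: 19.0, 0.6

(each reading ± 0.5 percentage points)

- the numbers in the tables scatter by 0.5 percentage points (one standard deviation)
- on the list of suspects stand: substrate -> intermediate; partner + intermediate -> target; target <-> isomer of the product; partner -> decomposed reagent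

- the moment within 30 h at which there is most target
- the amount of target, in percent of the substrate charged, at that time

I read the ladder from its fastest rung. Substrate already stood at 0% at the first sample, 0.417 h, so its step to intermediate came first. Target then reached a top reading of 26.7% at 1.33 h and sank to 19.0% at 5.00 h. That fall has a half-time of about 7.48 h, longer than the rise took, so I expected the top to lie where the rise ended. That top was about a quarter of the substrate charged, though partner had been charged at 2.5 equiv, so I suspected that partner was decaying to decomposed reagent while it coupled. My reckoning was:

partner yield = 26.7% / 2.5 = 10.7%

This is the target at the top of the curve per partner charged, a reading that carries the scatter.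

The forecast put the top at 1.1 h (0.8 h to 1.5 h) with 26.8% (25.8% to 27.8%), judging that “a later second maximum is unlikely”.

The flask peaked at 1.22 h with 27.1%, inside both ranges, a partner yield of 10.8%; at that moment 4.54% of the partner charge stood there, and intermediate stood at 69.6% of the substrate charged.

    substrate → intermediate (k = 17.0 h⁻¹)
    partner + intermediate → target (k = 8.90 L mol⁻¹ h⁻¹)
    target ⇌ isomer of the product (K = 1.70, k = 0.140 h⁻¹)
    partner → decomposed reagent (k = 2.20 h⁻¹)

In a neighbouring flask, the same recipe but with 6.20 equiv of partner, my 10.7% gave 66.3%, but that neighbouring flask reached 53.3%, twice the best target of the recipe flask, at a partner yield of 8.60%. At 30.0 h the neighbouring flask held intermediate at 37.6% of the substrate charged.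

The earlier runs and the new flask stem from a simulated flask on assumed constants; scatter was added.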